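Early on, maple and birch climb less far apart than their charges: at 25 min maple has made 68.9 mM of E from 150 mM of Z, and birch 85.8 mM from 220 mM. We read from this that the rate follows the charge with an order below one.

| flask | Z | X | E | time |
|---|---|---|---|---|
| maple | 150 mM | 15.0 mM |  |  |
| alder | 150 mM | 15.0 mM | 75.0 mM |  |
| birch | 220 mM | 15.0 mM |  |  |
| cedar | 310 mM | 15.0 mM |  | 92 min |

| run | time / min | [E] / mM |
|---|---|---|
| maple run | 3.7 | 12.7 |
| maple run | 7.0 | 21.9 |
| maple run | 13 | 39.0 |
| maple run | 25 | 68.9 |
| maple run | 48 | 103.5 |
| maple run | 92 | 132.5 |
| alder run | 3.7 | 87.8 |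
| alder run | 7.0 | 96.2 |
| alder run | 13 | 114.9 |
| alder run | 25 | 140.3 |
| alder run | 48 | 179.1 |
| alder run | 92 | 204.9 |
| birch run | 3.7 | 12.9 |
| birch run | 7.0 | 26.8 |
| birch run | 13 | 47.7 |
| birch run | 25 | 85.8 |
| birch run | 48 | 138.9 |
| birch run | 92 | 189.9 |

(scatter of a reading: 1 mM)

* apparent order in [Z] of the starting rate, round the charge of the maple run (the rate where two percent of its Z have turned into E) (one fixed amount of E, the same in the runs compared)
* E in the cedar run at 92 min, as a share of the Z charged

- Overall: Z -> E, with X as catalyst.
- Constant volume, constant temperature.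
- Bound and free are read together.
- An order is taken over about fifteen percent of the charge, up and down.

Alder, given 75.0 mM of E at the start, has made 104 mM more by 48 min against maple's 103.5 mM, so we leave added E out of the reckoning.

For a rate V·Z/(K + Z), with K the Michaelis constant, we use the clock, the quantity that a steady catalyst advances at V:

clock = E made + K · ln(Z charged / Z left)

Taking K as 150 mM, the figure of the maple charge, puts the order near there at K/(K + Z) = 0.500. The clock of maple at 25 min reads 161 mM, and birch reads 160 mM, so we read V as 6.45 mM min⁻¹.

At 92 min a steady catalyst would show 593 mM, but maple reads 455 mM and birch 488 mM. We read this as activity being lost, less of it in birch. Birch still reads a lower share at 92 min, 86.3% against 88.3% for maple, because maple's share would cost birch 517 mM of clock.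

For cedar we take the middle between birch's reading and the straight line through maple and birch, 531 mM:

clock of cedar ≈ 510 mM

The forecast gives an order of 0.5 and 81.5%, judging that “substrate appears to protect it”. Its share costs 506 mM of clock, so our middle gives a slightly higher 81.9%.

The flask gives an order of 0.48 and 82.1%, both within the margins.

    X + Z → E + X (3.588 M⁻¹ min⁻¹)
    2 X → 2 Lx (1.116 M⁻¹ min⁻¹)
    X + Z ⇌ XZ, settled at all times (8.850 M⁻¹)

The passing of 2 X into 2 Lx moves the readings by 8.6 times the scatter, root mean square. The clock of cedar comes to 512 mM, which is 86.4% of the steady figure. Birch reaches half its charge at 34.5 min, where its clock reads 214 mM, an average speed of 6.20 mM min⁻¹ against the early 6.45 mM min⁻¹.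

All runs were generated by integration with made-up constants; noise was put on by code.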